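The oxepene ring (O1, quaternary C2, C3, C4, C5=C6, C7) is disconnected between the neopentyl methylene C3 and the allylic methylene C4. The key step exploits C4–C5=C6 as an allyl unit: zerovalent nickel converts an E/Z mixture of a C4 allylic bromide into one equilibrating η3-allylnickel bromide that couples with the tethered C3 bromide at its unsubstituted terminus. Only the isomer with C7 cis to C4 can close the seven-membered ring, so C3–C4, the ring and the cis C5=C6 olefin arise in one operation. The acyclic dibromide precursor already holds the (R)-C2 tertiary ether (copper–bisoxazoline pyruvate aldol, then O–H insertion), the aryl ketone and the coumarate chain.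

Key step: step 14

Remark: the facial sense of the copper–bisoxazoline aldol (step 4) is taken over from pyruvate esters, where the (S,S) ligand gives the (S) adduct; with CH2Br in the place of CH3 the same attack is still named (S), so the (R,R) ligand is assigned to the (R) product needed here.
Abbreviations in names: TBS = tert-butyldimethylsilyl; TMSE = 2-(trimethylsilyl)ethyl; TBS-coumaroyl = (2E)-3-[4-(TBS-oxy)phenyl]prop-2-enoyl.

Step 1
Reactants: 1 1-(2,5-dihydroxyphenyl)ethanone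
Product: 2 1-[2,5-bis(TBS-oxy)phenyl]ethanone
Conditions: TBSCl, imidazole, DMF, rt
Reagents that add atoms: tert-butyldimethylsilyl chloride, CC(C)(C)[Si](C)(C)Cl
Why: Phenol silylation with silyl chloride and imidazole should mask both hydroquinone hydroxyls, the hydrogen-bonded ortho one included, as fluoride-labile ethers.

Step 2
Reactants: 2 1-[2,5-bis(TBS-oxy)phenyl]ethanone
Product: 3 {[1-(2,5-bis(TBS-oxy)phenyl)ethenyl]oxy}trimethylsilane
Conditions: TMSOTf, Et3N, CH2Cl2, 0 °C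
Reagents that add atoms: trimethylsilyl trifluoromethanesulfonate, C[Si](C)(C)OS(=O)(=O)C(F)(F)F
Why: Soft enolisation of the aryl methyl ketone (silyl triflate and amine) should give the only possible enol silane, the nucleophile for a Mukaiyama aldol.

Step 3
Reactants: 4 3-bromo-2-oxopropanoic acid; 5 2-(trimethylsilyl)ethanol
Product: 7 TMSE 3-bromo-2-oxopropanoate, via acyl chloride 6 (not isolated)
Conditions: Cl2CHOMe, 50 °C; then 5, CH2Cl2, 0 °C to rt
Reagents that add atoms: none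
Why: Acyl chloride formation from the α-keto acid with dichloromethyl methyl ether followed by alcoholysis should give the fluoride-labile ester without exposing the α-bromo ketone to base or nucleophilic catalysts.

Step 4
Reactants: 3 {[1-(2,5-bis(TBS-oxy)phenyl)ethenyl]oxy}trimethylsilane; 7 TMSE 3-bromo-2-oxopropanoate
Product: 9 TMSE (2R)-4-[2,5-bis(TBS-oxy)phenyl]-2-(bromomethyl)-2-hydroxy-4-oxobutanoate, via trimethylsilyl ether 8 (not isolated)
Conditions: Cu(OTf)2 (10 mol%), (R,R)-tBu-box (11 mol%), THF, −78 °C; then 1 M HCl, THF, 0 °C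
Reagents that add atoms: none
Why: In this Mukaiyama aldol catalysed by a copper–bisoxazoline Lewis acid, the square-planar chelate of the α-keto ester on divalent copper exposes one ketone face, and the (R,R) ligand is chosen so that the enol silane makes C2 (R), after which acid cleaves the silyl ether.

Step 5
Reactants: 10 bromoacetyl bromide; 11 ethanethiol
Product: 12 S-ethyl 2-bromoethanethioate
Conditions: pyridine, CH2Cl2, −20 °C
Reagents that add atoms: none
Why: S-Acylation of the thiol by the acyl bromide is far faster than displacement of the α-bromide and should give the bromothioacetate.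

Step 6
Reactants: 12 S-ethyl 2-bromoethanethioate
Product: 13 S-ethyl 2-diazoethanethioate
Conditions: TsNHNHTs, DBU, THF, 0 °C
Reagents that add atoms: N,N'-ditosylhydrazine, Cc1ccc(cc1)S(=O)(=O)NNS(=O)(=O)c1ccc(C)cc1
Why: N-Alkylation of the bis-sulfonylhydrazine by the α-bromo thioester and base-induced loss of two sulfinate ions (diazo synthesis from α-bromoacetates) should give the diazo thioester.

Step 7
Reactants: 9 TMSE (2R)-4-[2,5-bis(TBS-oxy)phenyl]-2-(bromomethyl)-2-hydroxy-4-oxobutanoate; 13 S-ethyl 2-diazoethanethioate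
Product: 14 TMSE (2R)-4-[2,5-bis(TBS-oxy)phenyl]-2-(bromomethyl)-2-[2-(ethylsulfanyl)-2-oxoethoxy]-4-oxobutanoate
Conditions: Rh2(OAc)4 (2 mol%), CH2Cl2, rt, slow addition of 13
Reagents that add atoms: none
Why: Rhodium-carbenoid O–H insertion should etherify the tertiary hydroxyl under neutral conditions, so that neither retro-aldol cleavage nor epoxide closure of the bromohydrin (both base-induced) can occur, 9 has no olefin to be cyclopropanated, and C2 is not touched.

Step 8
Reactants: 15 5-bromo-2-methylpent-2-ene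
Product: 16 (2E)-5-bromo-2-methylpent-2-en-1-ol
Conditions: SeO2 (cat.), t-BuOOH, CH2Cl2, rt
Reagents that add atoms: selenium dioxide, O=[Se]=O (catalytic carrier of the oxygen atom); tert-butyl hydroperoxide, CC(C)(C)OO (stoichiometric oxygen source)
Why: Riley allylic oxidation (ene reaction of SeO2, then [2,3]-sigmatropic shift) is selective for the (E)-methyl group of a trisubstituted olefin and should set the (E)-allylic alcohol.

Step 9
Reactants: 17 (2E)-3-(4-hydroxyphenyl)prop-2-enoic acid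
Product: 19 (2E)-3-[4-(TBS-oxy)phenyl]prop-2-enoic acid, via bis-silyl derivative 18 (not isolated)
Conditions: TBSCl, imidazole, DMF, rt; then AcOH, THF, H2O
Reagents that add atoms: tert-butyldimethylsilyl chloride, CC(C)(C)[Si](C)(C)Cl
Why: Silylation of both acidic hydroxyls followed by selective hydrolysis of the labile silyl ester should leave only the phenol protected.

Step 10
Reactants: 16 (2E)-5-bromo-2-methylpent-2-en-1-ol; 19 (2E)-3-[4-(TBS-oxy)phenyl]prop-2-enoic acid
Product: 20 (2E)-5-bromo-2-methylpent-2-en-1-yl (2E)-3-[4-(TBS-oxy)phenyl]prop-2-enoate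
Conditions: EDC·HCl, DMAP (cat.), CH2Cl2, 0 °C to rt
Reagents that add atoms: none
Why: Steglich esterification of the primary allylic alcohol should install the coumarate without touching either olefin geometry.

Step 11
Reactants: 14 TMSE (2R)-4-[2,5-bis(TBS-oxy)phenyl]-2-(bromomethyl)-2-[2-(ethylsulfanyl)-2-oxoethoxy]-4-oxobutanoate; 20 (2E)-5-bromo-2-methylpent-2-en-1-yl (2E)-3-[4-(TBS-oxy)phenyl]prop-2-enoate
Product: 22 TMSE (2R)-4-[2,5-bis(TBS-oxy)phenyl]-2-(bromomethyl)-2-{[(5E)-6-methyl-2-oxo-7-(TBS-coumaroyloxy)hept-5-en-1-yl]oxy}-4-oxobutanoate, via alkylzinc bromide 21 (not isolated)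
Conditions: 20, Zn dust, LiCl, THF, 40 °C; then 14, PdCl2(PPh3)2 (5 mol%), toluene, rt
Reagents that add atoms: none
Why: In this Fukuyama ketone synthesis, LiCl-promoted zinc insertion into the primary C–Br bond gives an ester-tolerant alkylzinc bromide that should couple with the thioester under palladium catalysis without touching the esters, the aryl ketone or the neopentyl bromide.

Step 12
Reactants: 22 TMSE (2R)-4-[2,5-bis(TBS-oxy)phenyl]-2-(bromomethyl)-2-{[(5E)-6-methyl-2-oxo-7-(TBS-coumaroyloxy)hept-5-en-1-yl]oxy}-4-oxobutanoate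
Product: 23 TMSE (2R)-4-[2,5-bis(TBS-oxy)phenyl]-2-(bromomethyl)-2-{[(5E)-2-ethenyl-2-hydroxy-6-methyl-7-(TBS-coumaroyloxy)hept-5-en-1-yl]oxy}-4-oxobutanoate (both epimers at the new carbinol carbon C6)
Conditions: CH2=CHMgBr, CeCl3, THF, −78 °C; sat. aq. NH4Cl at −78 °C
Reagents that add atoms: vinylmagnesium bromide, C=C[Mg]Br
Why: In this organocerium 1,2-addition the unhindered α-alkoxy ketone is far more electrophilic than the ortho-substituted neopentyl aryl ketone and the esters, the weakly basic cerium reagent avoids enolisation, and the uncontrolled carbinol centre C6 is immaterial because it becomes sp2 in step 13.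

Step 13
Reactants: 23 TMSE (2R)-4-[2,5-bis(TBS-oxy)phenyl]-2-(bromomethyl)-2-{[(5E)-2-ethenyl-2-hydroxy-6-methyl-7-(TBS-coumaroyloxy)hept-5-en-1-yl]oxy}-4-oxobutanoate
Product: 24 TMSE (2R)-4-[2,5-bis(TBS-oxy)phenyl]-2-(bromomethyl)-2-({4-bromo-2-[(3E)-4-methyl-5-(TBS-coumaroyloxy)pent-3-en-1-yl]but-2-en-1-yl}oxy)-4-oxobutanoate (E/Z mixture at the new C5=C6 bond)
Conditions: PBr3, pyridine (cat.), Et2O, −20 to 0 °C
Reagents that add atoms: phosphorus tribromide, BrP(Br)Br
Why: SN2′ bromination of a tertiary vinyl carbinol (the linalool-to-geranyl bromide type) should place bromide on the terminal carbon C4 and move the double bond to C5=C6 as an E/Z mixture, which the next step tolerates.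

Step 14
Reactants: 24 TMSE (2R)-4-[2,5-bis(TBS-oxy)phenyl]-2-(bromomethyl)-2-({4-bromo-2-[(3E)-4-methyl-5-(TBS-coumaroyloxy)pent-3-en-1-yl]but-2-en-1-yl}oxy)-4-oxobutanoate
Product: 26 TMSE (2R)-2-{2-[2,5-bis(TBS-oxy)phenyl]-2-oxoethyl}-6-[(3E)-4-methyl-5-(TBS-coumaroyloxy)pent-3-en-1-yl]-2,3,4,7-tetrahydrooxepine-2-carboxylate, via allylnickel bromide 25 (not isolated)
Conditions: Ni(cod)2 (1.5 equiv), THF, −10 °C; then DMF, high dilution, 25 to 45 °C
Reagents that add atoms: none
Why: Zerovalent nickel should insert into the allylic C4–Br bond of either olefin isomer to give one η3-allylnickel bromide 25 (divalent nickel), whose syn and anti forms interconvert through η1 forms, as the loss of E/Z integrity in couplings of geranyl- and nerylnickel bromides shows; in DMF a monovalent-nickel radical chain abstracts bromine from the neopentyl C3–Br, the C3 radical is captured at nickel, and reductive elimination from the trivalent alkyl(allyl)nickel forms C3–C4. The closest known reaction is the coupling of π-allylnickel halides with alkyl halides, including its ring-forming variants. The oxepene ring (O1, C2 to C7) closes by C–C bond formation at the unsubstituted allyl terminus C4, a seven-membered closure that is endo with respect to the allyl unit because C5 and C6 end inside the ring. No new stereocentre arises: C2 is not touched, and the C5=C6 geometry is fixed as ring-cis because only the allyl isomer with C7 cis to C4 can cyclise, so the E/Z mixture converges. The step needs attack at C4 rather than C6 and ring closure rather than intermolecular coupling: C6 is fully substituted, C3–Ni has no β-hydrogen because C2 is quaternary, C5=C6 is tied up as the allyl ligand before any C3 radical exists (so 5-exo addition to C6 is not available), and high dilution disfavours dimerisation.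

Step 15
Reactants: 26 TMSE (2R)-2-{2-[2,5-bis(TBS-oxy)phenyl]-2-oxoethyl}-6-[(3E)-4-methyl-5-(TBS-coumaroyloxy)pent-3-en-1-yl]-2,3,4,7-tetrahydrooxepine-2-carboxylate
Product: 27 (2R)-2-[2-(2,5-dihydroxyphenyl)-2-oxoethyl]-6-[(3E)-5-{[(2E)-3-(4-hydroxyphenyl)prop-2-enoyl]oxy}-4-methylpent-3-en-1-yl]-2,3,4,7-tetrahydrooxepine-2-carboxylic acid (CNP0602535.1)
Conditions: TBAF, AcOH, THF, 0 °C to rt
Reagents that add atoms: none
Why: Fluoride-induced global desilylation should cleave the three aryl silyl ethers and fragment the 2-(trimethylsilyl)ethyl ester to ethene, silyl fluoride and the free acid, with acetic acid buffering to protect the β-alkoxy ketone from E1cB ring opening and the allylic coumarate from acyl transfer.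

Compound list
1 | 1-(2,5-dihydroxyphenyl)ethanone | CC(=O)c1cc(O)ccc1O | starting material
2 | 1-[2,5-bis(TBS-oxy)phenyl]ethanone | CC(=O)c1cc(O[Si](C)(C)C(C)(C)C)ccc1O[Si](C)(C)C(C)(C)C | intermediate
3 | {[1-(2,5-bis(TBS-oxy)phenyl)ethenyl]oxy}trimethylsilane | C=C(O[Si](C)(C)C)c1cc(O[Si](C)(C)C(C)(C)C)ccc1O[Si](C)(C)C(C)(C)C | intermediate
4 | 3-bromo-2-oxopropanoic acid (bromopyruvic acid) | OC(=O)C(=O)CBr | starting material
5 | 2-(trimethylsilyl)ethanol | C[Si](C)(C)CCO | starting material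
6 | 3-bromo-2-oxopropanoyl chloride (not isolated) | ClC(=O)C(=O)CBr | intermediate
7 | TMSE 3-bromo-2-oxopropanoate | C[Si](C)(C)CCOC(=O)C(=O)CBr | intermediate
8 | TMSE (2R)-4-[2,5-bis(TBS-oxy)phenyl]-2-(bromomethyl)-4-oxo-2-(trimethylsilyloxy)butanoate (not isolated) | BrC[C@@](CC(=O)c1cc(O[Si](C)(C)C(C)(C)C)ccc1O[Si](C)(C)C(C)(C)C)(C(=O)OCC[Si](C)(C)C)O[Si](C)(C)C | intermediate
9 | TMSE (2R)-4-[2,5-bis(TBS-oxy)phenyl]-2-(bromomethyl)-2-hydroxy-4-oxobutanoate | BrC[C@@](CC(=O)c1cc(O[Si](C)(C)C(C)(C)C)ccc1O[Si](C)(C)C(C)(C)C)(C(=O)OCC[Si](C)(C)C)O | intermediate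
10 | bromoacetyl bromide | BrCC(=O)Br | starting material
11 | ethanethiol | CCS | starting material
12 | S-ethyl 2-bromoethanethioate | CCSC(=O)CBr | intermediate
13 | S-ethyl 2-diazoethanethioate | CCSC(=O)C=[N+]=[N-] | intermediate
14 | TMSE (2R)-4-[2,5-bis(TBS-oxy)phenyl]-2-(bromomethyl)-2-[2-(ethylsulfanyl)-2-oxoethoxy]-4-oxobutanoate | BrC[C@@](CC(=O)c1cc(O[Si](C)(C)C(C)(C)C)ccc1O[Si](C)(C)C(C)(C)C)(C(=O)OCC[Si](C)(C)C)OCC(=O)SCC | intermediate
15 | 5-bromo-2-methylpent-2-ene | BrCCC=C(C)C | starting material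
16 | (2E)-5-bromo-2-methylpent-2-en-1-ol | BrCC/C=C(\C)CO | intermediate
17 | (2E)-3-(4-hydroxyphenyl)prop-2-enoic acid (p-coumaric acid) | OC(=O)/C=C/c1ccc(O)cc1 | starting material
18 | TBS (2E)-3-[4-(TBS-oxy)phenyl]prop-2-enoate (not isolated) | CC(C)(C)[Si](C)(C)OC(=O)/C=C/c1ccc(O[Si](C)(C)C(C)(C)C)cc1 | intermediate
19 | (2E)-3-[4-(TBS-oxy)phenyl]prop-2-enoic acid | OC(=O)/C=C/c1ccc(O[Si](C)(C)C(C)(C)C)cc1 | intermediate
20 | (2E)-5-bromo-2-methylpent-2-en-1-yl (2E)-3-[4-(TBS-oxy)phenyl]prop-2-enoate | BrCC/C=C(\C)COC(=O)/C=C/c1ccc(O[Si](C)(C)C(C)(C)C)cc1 | intermediate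
21 | bromo[(3E)-4-methyl-5-(TBS-coumaroyloxy)pent-3-en-1-yl]zinc (not isolated) | Br[Zn]CC/C=C(\C)COC(=O)/C=C/c1ccc(O[Si](C)(C)C(C)(C)C)cc1 | intermediate
22 | TMSE (2R)-4-[2,5-bis(TBS-oxy)phenyl]-2-(bromomethyl)-2-{[(5E)-6-methyl-2-oxo-7-(TBS-coumaroyloxy)hept-5-en-1-yl]oxy}-4-oxobutanoate | BrC[C@@](CC(=O)c1cc(O[Si](C)(C)C(C)(C)C)ccc1O[Si](C)(C)C(C)(C)C)(C(=O)OCC[Si](C)(C)C)OCC(=O)CC/C=C(\C)COC(=O)/C=C/c1ccc(O[Si](C)(C)C(C)(C)C)cc1 | intermediate
23 | TMSE (2R)-4-[2,5-bis(TBS-oxy)phenyl]-2-(bromomethyl)-2-{[(5E)-2-ethenyl-2-hydroxy-6-methyl-7-(TBS-coumaroyloxy)hept-5-en-1-yl]oxy}-4-oxobutanoate, both carbinol epimers | BrC[C@@](CC(=O)c1cc(O[Si](C)(C)C(C)(C)C)ccc1O[Si](C)(C)C(C)(C)C)(C(=O)OCC[Si](C)(C)C)OCC(O)(C=C)CC/C=C(\C)COC(=O)/C=C/c1ccc(O[Si](C)(C)C(C)(C)C)cc1 | intermediate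
24 | TMSE (2R)-4-[2,5-bis(TBS-oxy)phenyl]-2-(bromomethyl)-2-({4-bromo-2-[(3E)-4-methyl-5-(TBS-coumaroyloxy)pent-3-en-1-yl]but-2-en-1-yl}oxy)-4-oxobutanoate, E/Z mixture at the but-2-ene | BrC[C@@](CC(=O)c1cc(O[Si](C)(C)C(C)(C)C)ccc1O[Si](C)(C)C(C)(C)C)(C(=O)OCC[Si](C)(C)C)OCC(=CCBr)CC/C=C(\C)COC(=O)/C=C/c1ccc(O[Si](C)(C)C(C)(C)C)cc1 | intermediate
25 | bromo(η3-allyl)nickel complex of 24 at C4–C5–C6, drawn in its σ-form with nickel on C4 (not isolated) | BrC[C@@](CC(=O)c1cc(O[Si](C)(C)C(C)(C)C)ccc1O[Si](C)(C)C(C)(C)C)(C(=O)OCC[Si](C)(C)C)OCC(=CC[Ni]Br)CC/C=C(\C)COC(=O)/C=C/c1ccc(O[Si](C)(C)C(C)(C)C)cc1 | intermediate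
26 | TMSE (2R)-2-{2-[2,5-bis(TBS-oxy)phenyl]-2-oxoethyl}-6-[(3E)-4-methyl-5-(TBS-coumaroyloxy)pent-3-en-1-yl]-2,3,4,7-tetrahydrooxepine-2-carboxylate | C/C(=C\CCC1=CCC[C@@](CC(=O)c2cc(O[Si](C)(C)C(C)(C)C)ccc2O[Si](C)(C)C(C)(C)C)(C(=O)OCC[Si](C)(C)C)OC1)COC(=O)/C=C/c1ccc(O[Si](C)(C)C(C)(C)C)cc1 | intermediate
27 | (2R)-2-[2-(2,5-dihydroxyphenyl)-2-oxoethyl]-6-[(3E)-5-{[(2E)-3-(4-hydroxyphenyl)prop-2-enoyl]oxy}-4-methylpent-3-en-1-yl]-2,3,4,7-tetrahydrooxepine-2-carboxylic acid | C/C(=C\CCC1=CCC[C@@](CC(=O)c2cc(O)ccc2O)(C(=O)O)OC1)COC(=O)/C=C/c1ccc(O)cc1 | target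

Total step count: 15 steps.
Longest linear sequence: 9 steps (steps 1, 2, 4, 7, 11, 12, 13, 14, 15, from compound 1).

Steps most likely to fail

Step 14 (key step). The allylnickel intermediate may add to the aryl ketone carbonyl, couple between two molecules, or fragment by β-alkoxy elimination at C2 before reductive elimination. The fallback sets out from 14 and comes back at 26; it closes C3–C4 by a radical conjugate addition in place of the allyl coupling. Thioester 14 would be coupled with vinylzinc bromide (PdCl2(PPh3)2, toluene) to the vinyl ketone F1. Bu3SnH and AIBN under high dilution should then give the ring ketone F2 by 7-endo-trig attack of the C3 radical on the unsubstituted β-carbon C4 of the enone. Kinetic enolisation at the unhindered ring methylene C5 (LiN(SiMe3)2, PhNTf2, THF, −78 °C) would give the enol triflate F3, and Negishi coupling of F3 with zinc reagent 21 (Pd(PPh3)4, THF) would give 26.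

Step 7. Slow insertion into the hindered, hydrogen-bonded tertiary hydroxyl may let carbenoid dimerisation or attack on the electron-rich arene take over. The fallback sets out from 9 and comes back at 14; it builds the ether stepwise under acid and oxidative conditions. Alcohol 9 would be O-allylated with allyl 2,2,2-trichloroacetimidate (TfOH cat., CH2Cl2/cyclohexane) to the allyl ether F4, which has no other olefin. Lemieux–Johnson cleavage (OsO4 cat., NaIO4, 2,6-lutidine) would give the aldehyde F5, Pinnick oxidation (NaClO2, NaH2PO4, 2-methylbut-2-ene) the acid F6, and thioesterification with 11 (DCC, DMAP) would give 14.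

Step 12. The vinyl reagent may also add to the aryl ketone, enolise it with β-elimination of O1, or the new tertiary alkoxide may lactonise onto the C1 ester. The fallback sets out from 22 and comes back at 24; it avoids the tertiary alkoxide by olefination. Wittig reaction of the activated α-alkoxy ketone 22 with (triphenylphosphoranylidene)acetaldehyde (toluene, 90 °C) would give the enal F7, whose E/Z ratio is immaterial. Luche reduction (NaBH4, CeCl3, MeOH, −78 °C) would give the primary allylic alcohol F8, and Appel bromination (CBr4, PPh3, CH2Cl2, 0 °C) would give 24.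

Further compounds
F1 | step 14 | TMSE (2R)-4-[2,5-bis(TBS-oxy)phenyl]-2-(bromomethyl)-4-oxo-2-[(2-oxobut-3-en-1-yl)oxy]butanoate | BrC[C@@](CC(=O)c1cc(O[Si](C)(C)C(C)(C)C)ccc1O[Si](C)(C)C(C)(C)C)(C(=O)OCC[Si](C)(C)C)OCC(=O)C=C
F2 | step 14 | TMSE (2R)-2-{2-[2,5-bis(TBS-oxy)phenyl]-2-oxoethyl}-6-oxooxepane-2-carboxylate | O=C1CCC[C@@](CC(=O)c2cc(O[Si](C)(C)C(C)(C)C)ccc2O[Si](C)(C)C(C)(C)C)(C(=O)OCC[Si](C)(C)C)OC1
F3 | step 14 | TMSE (2R)-2-{2-[2,5-bis(TBS-oxy)phenyl]-2-oxoethyl}-6-{[(trifluoromethyl)sulfonyl]oxy}-2,3,4,7-tetrahydrooxepine-2-carboxylate | FC(F)(F)S(=O)(=O)OC1=CCC[C@@](CC(=O)c2cc(O[Si](C)(C)C(C)(C)C)ccc2O[Si](C)(C)C(C)(C)C)(C(=O)OCC[Si](C)(C)C)OC1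
F4 | step 7 | TMSE (2R)-4-[2,5-bis(TBS-oxy)phenyl]-2-(bromomethyl)-4-oxo-2-(prop-2-en-1-yloxy)butanoate | BrC[C@@](CC(=O)c1cc(O[Si](C)(C)C(C)(C)C)ccc1O[Si](C)(C)C(C)(C)C)(C(=O)OCC[Si](C)(C)C)OCC=C
F5 | step 7 | TMSE (2R)-4-[2,5-bis(TBS-oxy)phenyl]-2-(bromomethyl)-4-oxo-2-(2-oxoethoxy)butanoate | BrC[C@@](CC(=O)c1cc(O[Si](C)(C)C(C)(C)C)ccc1O[Si](C)(C)C(C)(C)C)(C(=O)OCC[Si](C)(C)C)OCC=O
F6 | step 7 | ({(2R)-4-[2,5-bis(TBS-oxy)phenyl]-1-bromo-4-oxo-2-{[2-(trimethylsilyl)ethoxy]carbonyl}butan-2-yl}oxy)acetic acid | BrC[C@@](CC(=O)c1cc(O[Si](C)(C)C(C)(C)C)ccc1O[Si](C)(C)C(C)(C)C)(C(=O)OCC[Si](C)(C)C)OCC(=O)O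
F7 | step 12 | TMSE (2R)-4-[2,5-bis(TBS-oxy)phenyl]-2-(bromomethyl)-2-({2-[(3E)-4-methyl-5-(TBS-coumaroyloxy)pent-3-en-1-yl]-4-oxobut-2-en-1-yl}oxy)-4-oxobutanoate, E/Z mixture at the but-2-ene | BrC[C@@](CC(=O)c1cc(O[Si](C)(C)C(C)(C)C)ccc1O[Si](C)(C)C(C)(C)C)(C(=O)OCC[Si](C)(C)C)OCC(=CC=O)CC/C=C(\C)COC(=O)/C=C/c1ccc(O[Si](C)(C)C(C)(C)C)cc1
F8 | step 12 | TMSE (2R)-4-[2,5-bis(TBS-oxy)phenyl]-2-(bromomethyl)-2-({4-hydroxy-2-[(3E)-4-methyl-5-(TBS-coumaroyloxy)pent-3-en-1-yl]but-2-en-1-yl}oxy)-4-oxobutanoate, E/Z mixture at the but-2-ene | BrC[C@@](CC(=O)c1cc(O[Si](C)(C)C(C)(C)C)ccc1O[Si](C)(C)C(C)(C)C)(C(=O)OCC[Si](C)(C)C)OCC(=CCO)CC/C=C(\C)COC(=O)/C=C/c1ccc(O[Si](C)(C)C(C)(C)C)cc1
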